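## Plan

1. Bicycle numbering used throughout: C1 (bridgehead, Me), C2 (quaternary, Me and aryl), C3H2, C4H2, C5H (bridgehead), C6H2. The retrosynthesis first cuts the two C–Br bonds and raises C3–C4 to an alkene. It then cuts C5–C1 and C5–C6 together, which opens both carbocycles to an acyclic hex-1-en-5-yne.
2. Enabling feature: the cyclopentane (C1–C5) and the cyclopropane (C1, C5, C6) share the C1–C5 edge. C5 carries only H and sits next to the unsubstituted C4H2–C3H2 unit. C5 is therefore a latent carbene (terminal alkyne carbon) and the C1(Me)–C6H2 edge is a latent isopropenyl group.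
3. The enyne comes from a 3,3-disubstituted benzofuran-2-one. The lactone C=O becomes C1 and its methyl group plus C6 (2 MeLi, then loss of water). C3–C5 come from propargyl bromide, and the lactone comes from an aryl bromide and a propanoate.
4. Ring order in the forward direction: arene (bought), then the temporary lactone ring (closed in step 2, opened in step 4). Cyclopropane and cyclopentane then form in one event in step 7. The C1–C5 bond completes the cyclopentane, and no ring is closed afterwards.
5. Stereochemistry: C2 is set by chiral phase-transfer propargylation (step 3). C1 and C5 are set in step 7 by relay from C2 (allylic strain, with a forced cis fusion).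

Key step: step 7

Assumption: the sense of induction of the phase-transfer catalyst cannot be assigned with certainty in advance, so the catalyst antipode that delivers (S)-7 is used.

## Route

Step 1
Reactants: 1 1-bromo-2-methoxy-4-methylbenzene; 2 tert-butyl propanoate
Product: 3 tert-butyl 2-(2-methoxy-4-methylphenyl)propanoate (racemic)
Conditions: LiHMDS, Pd(dba)2 (cat.), P(t-Bu)3 (cat.), toluene, rt
Reagents that add atoms: none
Why: Pd-catalysed α-arylation of an ester enolate, in which the tert-butyl ester suppresses Claisen condensation and the bulky electron-rich phosphine tolerates the ortho-methoxy group; the new centre forms racemic and is erased by enolisation in step 3.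

Step 2
Reactants: 3 tert-butyl 2-(2-methoxy-4-methylphenyl)propanoate
Product: 5 3,6-dimethyl-1-benzofuran-2(3H)-one (racemic), via hydroxy acid 4 (not isolated)
Conditions: BBr3, CH2Cl2, −78 °C to rt; then H2O
Reagents that add atoms: none
Why: Lewis-acid cleavage of the aryl methyl ether and the tert-butyl ester gives an o-hydroxyaryl acid that should lactonise spontaneously to the five-membered temporary ring, which acidifies C3–H and ties the aryl group back for step 3.

Step 3
Reactants: 5 3,6-dimethyl-1-benzofuran-2(3H)-one; 6 3-bromoprop-1-yne (propargyl bromide)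
Product: 7 (3S)-3,6-dimethyl-3-(prop-2-yn-1-yl)-1-benzofuran-2(3H)-one
Conditions: C2-symmetric N-spiro bis(binaphthyl)ammonium bromide bearing 3,4,5-F3C6H2 groups (cat.), solid Cs2CO3, toluene, −20 °C
Reagents that add atoms: none
Why: Asymmetric phase-transfer alkylation, in which the flat aromatic 2-oxidobenzofuran enolate forms a tight ion pair with the chiral ammonium cation, one face is shielded, and SN2 attack on propargyl bromide sets the quaternary centre (future C2).

Step 4
Reactants: 7 (3S)-3,6-dimethyl-3-(prop-2-yn-1-yl)-1-benzofuran-2(3H)-one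
Product: 9 2-[(3S)-2-hydroxy-2,3-dimethylhex-5-yn-3-yl]-5-methylphenol, via methyl ketone 8 (not isolated)
Conditions: MeLi (excess), CeCl3, THF, −78 to 0 °C; then H2O
Reagents that add atoms: methyllithium, [Li]C
Why: Double addition of an organocerium methyl nucleophile to an aryl ester, in which phenoxide leaves after the first addition, cerium suppresses enolisation of the hindered methyl ketone, and the quaternary centre cannot epimerise.

Step 5
Reactants: 9 2-[(3S)-2-hydroxy-2,3-dimethylhex-5-yn-3-yl]-5-methylphenol
Product: 10 (3S)-3-[2-(tert-butyldimethylsilyloxy)-4-methylphenyl]-2,3-dimethylhex-5-yn-2-ol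
Conditions: TBSCl, imidazole, DMF, rt
Reagents that add atoms: tert-butyldimethylsilyl chloride (TBSCl), CC(C)(C)[Si](C)(C)Cl
Why: Chemoselective silylation of the acidic phenol over the neopentyl-type tertiary alcohol gives a fluoride-labile helper group that later blocks O-attack on the alkyne and enlarges the aryl group.

Step 6
Reactants: 10 (3S)-3-[2-(tert-butyldimethylsilyloxy)-4-methylphenyl]-2,3-dimethylhex-5-yn-2-ol
Product: 11 tert-butyl{2-[(3R)-2,3-dimethylhex-1-en-5-yn-3-yl]-5-methylphenoxy}dimethylsilane
Conditions: methyl N-(triethylammoniosulfonyl)carbamate (Burgess reagent), toluene, 70 °C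
Reagents that add atoms: none
Why: Burgess dehydration by syn elimination of the sulfamate ester under non-acidic conditions, where only the two equivalent methyl groups carry β-hydrogens, so the isopropenyl group is the only possible alkene (the descriptor changes for priority reasons only).

Step 7
Reactants: 11 tert-butyl{2-[(3R)-2,3-dimethylhex-1-en-5-yn-3-yl]-5-methylphenoxy}dimethylsilane
Product: 13 tert-butyl{2-[(1S,4R,5S)-4,5-dimethylbicyclo[3.1.0]hex-2-en-4-yl]-5-methylphenoxy}dimethylsilane, via cyclopropyl gold carbene 12 (not isolated)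
Conditions: Ph3PAuNTf2 (2 mol%), CH2Cl2, rt
Reagents that add atoms: none
Why: Cationic gold(I) binds the terminal alkyne, the 1,1-disubstituted alkene attacks the terminal alkyne carbon (future C5) with C6 leading and C1 following to give cyclopropyl gold carbene 12, and a 1,2-hydride shift from C3H2 to the carbene carbon C4 with loss of gold leaves the C3=C4 alkene. The closest known reaction type is the gold(I)- or platinum(II)-catalysed cycloisomerisation of 1,5-enynes to bicyclo[3.1.0]hex-2-enes. The cyclopentane closes 5-endo-dig (exo with respect to the alkene) through the C1–C5 bond, and the cyclopropane closes in the same event through C5–C6 as a formal intramolecular [2+1] addition of an alkyne-derived carbene. C1 and C5 can only form cis to each other, and their sense relative to C2 is set by allylic strain: in the reactive rotamer about C2–C1 the propargyl arm stands over the alkene face, one remaining C2 substituent lies beside the vinylic methyl group and the other beside =CH2, so the bulky o-silyloxyaryl group should take the =CH2 side and end cis to C6, with the two methyl groups cis as in the target. The step needs this facial selectivity, and it needs chemoselectivity for the alkene as nucleophile, which is secured by the silylated phenol (no O-attack on the alkyne) and by the free arene position next to C2 being meta to both donor groups (no hydroarylation). The two hydrogens on C3 should make the hydride shift faster than the ring expansion to cyclohexadienes that occurs when this position is fully substituted.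

Step 8
Reactants: 13 tert-butyl{2-[(1S,4R,5S)-4,5-dimethylbicyclo[3.1.0]hex-2-en-4-yl]-5-methylphenoxy}dimethylsilane
Product: 14 tert-butyl{2-[(1S,2R,5R)-1,2-dimethylbicyclo[3.1.0]hexan-2-yl]-5-methylphenoxy}dimethylsilane
Conditions: 2-nitrobenzenesulfonohydrazide (excess), Et3N, CH2Cl2, rt
Reagents that add atoms: none
Why: Diimide reduction transfers H2 in a concerted way to the strained cis-disubstituted cyclopentene without a metal surface, radical or cation, so the vinylcyclopropane should not open and no stereocentre is touched.

Step 9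
Reactants: 14 tert-butyl{2-[(1S,2R,5R)-1,2-dimethylbicyclo[3.1.0]hexan-2-yl]-5-methylphenoxy}dimethylsilane
Product: 15 2-[(1S,2R,5R)-1,2-dimethylbicyclo[3.1.0]hexan-2-yl]-5-methylphenol
Conditions: TBAF, THF, 0 °C
Reagents that add atoms: none
Why: Fluoride-induced desilylation of an aryl silyl ether under non-acidic conditions, which matters because acid would add the free phenol to the cyclopropane.

Step 10
Reactants: 15 2-[(1S,2R,5R)-1,2-dimethylbicyclo[3.1.0]hexan-2-yl]-5-methylphenol
Product: 17 2,4-dibromo-6-[(1S,2R,5R)-1,2-dimethylbicyclo[3.1.0]hexan-2-yl]-3-methylphenol (target), via monobromide laurinterol 16 (not isolated)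
Conditions: NBS (2.05 equiv), solid NaHCO3, MeCN, 0 °C to rt, dark
Reagents that add atoms: N-bromosuccinimide (NBS), O=C1CCC(=O)N1Br
Why: Twofold electrophilic aromatic bromination, in which OH directs to its para and its only free ortho position (both also ortho to the methyl group), the remaining C–H is meta to OH, and NBS releases no HBr that could open the cyclopropane.

## Compound list

1 | 1-bromo-2-methoxy-4-methylbenzene | COc1cc(C)ccc1Br | starting material
2 | tert-butyl propanoate | CCC(=O)OC(C)(C)C | starting material
3 | tert-butyl 2-(2-methoxy-4-methylphenyl)propanoate (racemic) | COc1cc(C)ccc1C(C)C(=O)OC(C)(C)C | intermediate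
4 | 2-(2-hydroxy-4-methylphenyl)propanoic acid (racemic, not isolated) | Cc1ccc(C(C)C(=O)O)c(O)c1 | intermediate
5 | 3,6-dimethyl-1-benzofuran-2(3H)-one (racemic) | Cc1ccc2c(c1)OC(=O)C2C | intermediate
6 | 3-bromoprop-1-yne | C#CCBr | starting material
7 | (3S)-3,6-dimethyl-3-(prop-2-yn-1-yl)-1-benzofuran-2(3H)-one | Cc1ccc2c(c1)OC(=O)[C@@]2(C)CC#C | intermediate
8 | (3S)-3-(2-hydroxy-4-methylphenyl)-3-methylhex-5-yn-2-one (present as lithium phenoxide, not isolated) | Cc1ccc([C@](C)(CC#C)C(C)=O)c(O)c1 | intermediate
9 | 2-[(3S)-2-hydroxy-2,3-dimethylhex-5-yn-3-yl]-5-methylphenol | Cc1ccc([C@](C)(CC#C)C(C)(C)O)c(O)c1 | intermediate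
10 | (3S)-3-[2-(tert-butyldimethylsilyloxy)-4-methylphenyl]-2,3-dimethylhex-5-yn-2-ol | Cc1ccc([C@](C)(CC#C)C(C)(C)O)c(O[Si](C)(C)C(C)(C)C)c1 | intermediate
11 | tert-butyl{2-[(3R)-2,3-dimethylhex-1-en-5-yn-3-yl]-5-methylphenoxy}dimethylsilane | Cc1ccc([C@](C)(CC#C)C(C)=C)c(O[Si](C)(C)C(C)(C)C)c1 | intermediate
12 | cyclopropyl gold carbene: (Ph3P)Au bound as carbene at C4 of the 2-aryl-1,2-dimethylbicyclo[3.1.0]hexane skeleton, same spatial arrangement as 13, NTf2 salt (not isolated) | Cc1ccc([C@]2(C)CC(=[Au][P+](c3ccccc3)(c3ccccc3)c3ccccc3)[C@@H]3C[C@@]32C)c(O[Si](C)(C)C(C)(C)C)c1.O=S(=O)([N-]S(=O)(=O)C(F)(F)F)C(F)(F)F | intermediate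
13 | tert-butyl{2-[(1S,4R,5S)-4,5-dimethylbicyclo[3.1.0]hex-2-en-4-yl]-5-methylphenoxy}dimethylsilane | Cc1ccc([C@]2(C)C=C[C@@H]3C[C@@]32C)c(O[Si](C)(C)C(C)(C)C)c1 | intermediate
14 | tert-butyl{2-[(1S,2R,5R)-1,2-dimethylbicyclo[3.1.0]hexan-2-yl]-5-methylphenoxy}dimethylsilane | Cc1ccc([C@]2(C)CC[C@@H]3C[C@@]32C)c(O[Si](C)(C)C(C)(C)C)c1 | intermediate
15 | 2-[(1S,2R,5R)-1,2-dimethylbicyclo[3.1.0]hexan-2-yl]-5-methylphenol | Cc1ccc([C@]2(C)CC[C@@H]3C[C@@]32C)c(O)c1 | intermediate
16 | 4-bromo-2-[(1S,2R,5R)-1,2-dimethylbicyclo[3.1.0]hexan-2-yl]-5-methylphenol (laurinterol, not isolated) | Cc1cc(O)c([C@]2(C)CC[C@@H]3C[C@@]32C)cc1Br | intermediate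
17 | 2,4-dibromo-6-[(1S,2R,5R)-1,2-dimethylbicyclo[3.1.0]hexan-2-yl]-3-methylphenol | Cc1c(Br)cc([C@]2(C)CC[C@@H]3C[C@@]32C)c(O)c1Br | target

## Step count and risks

Total step count: 10. Longest linear sequence: 10 (from 1).

**Step 7.**
- What may go wrong: the two faces of the isopropenyl group may be poorly discriminated, so that the cyclopropane is partly built away from the aryl group. The carbene may also leak into six-membered-ring isomers.
- Fallback: it sets out from 11 and returns at 14, bypassing step 8, and no longer uses the alkyne as carbene source.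
- The alkyne of 11 is hydroborated with dicyclohexylborane and oxidised with NaBO3 to (4R)-4-[2-(tert-butyldimethylsilyloxy)-4-methylphenyl]-4,5-dimethylhex-5-enal F1.
- Hydrazine converts this into (4R)-4-[2-(tert-butyldimethylsilyloxy)-4-methylphenyl]-4,5-dimethylhex-5-enal hydrazone F2.
- Iodine and Et3N give tert-butyl{2-[(3R)-6,6-diiodo-2,3-dimethylhex-1-en-3-yl]-5-methylphenoxy}dimethylsilane F3.
- Et2Zn in CH2Cl2 then generates an α-iodoalkylzinc carbenoid that cyclopropanates the isopropenyl group in an intramolecular Simmons–Smith reaction, giving 14 at the saturated level.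
- The compact, later transition state should respond more strongly to the aryl/methyl difference at C2. Any diastereomer would be removed by chromatography at 14.

**Step 3.**
- What may go wrong: face discrimination in the ion pair may be insufficient. An uncatalysed background alkylation or O-alkylation would also erode the optical purity.
- Fallback: it sets out from 5 and returns at 9, replacing the SN2 alkylation with a metal-controlled allylation.
- Pd-catalysed asymmetric allylic alkylation of 5 uses 2-chloroallyl methyl carbonate and a C2-symmetric bis(2-diphenylphosphinobenzamide) ligand. It gives (3S)-3-(2-chloroprop-2-en-1-yl)-3,6-dimethyl-1-benzofuran-2(3H)-one F4.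
- MeLi/CeCl3 opens F4 to 2-[(3S)-5-chloro-2-hydroxy-2,3-dimethylhex-5-en-3-yl]-5-methylphenol F5.
- Excess LDA removes HCl from the vinyl chloride to unmask the terminal alkyne of 9.

**Step 6.**
- What may go wrong: the hindered sulfamate may ionise, followed by a 1,2-aryl shift through a phenonium ion. Activation of the neopentyl-type alcohol may also be sluggish.
- Fallback: it sets out from 7 and returns at 11, and builds the alkene by carbonyl olefination instead of elimination.
- Lactone 7 is opened with MeNH(OMe)·HCl and i-PrMgCl to (2S)-2-(2-hydroxy-4-methylphenyl)-N-methoxy-N,2-dimethylpent-4-ynamide F6.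
- Silylation with TBSCl and imidazole gives (2S)-2-[2-(tert-butyldimethylsilyloxy)-4-methylphenyl]-N-methoxy-N,2-dimethylpent-4-ynamide F7.
- MeLi converts F7 into (3S)-3-[2-(tert-butyldimethylsilyloxy)-4-methylphenyl]-3-methylhex-5-yn-2-one F8.
- Wittig methylenation with excess Ph3P=CH2 in warm toluene gives 11.

## Further compounds

F1 | step 7 | (4R)-4-[2-(tert-butyldimethylsilyloxy)-4-methylphenyl]-4,5-dimethylhex-5-enal | Cc1ccc([C@](C)(CCC=O)C(C)=C)c(O[Si](C)(C)C(C)(C)C)c1
F2 | step 7 | (4R)-4-[2-(tert-butyldimethylsilyloxy)-4-methylphenyl]-4,5-dimethylhex-5-enal hydrazone | Cc1ccc([C@](C)(CCC=NN)C(C)=C)c(O[Si](C)(C)C(C)(C)C)c1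
F3 | step 7 | tert-butyl{2-[(3R)-6,6-diiodo-2,3-dimethylhex-1-en-3-yl]-5-methylphenoxy}dimethylsilane | Cc1ccc([C@](C)(CCC(I)I)C(C)=C)c(O[Si](C)(C)C(C)(C)C)c1
F4 | step 3 | (3S)-3-(2-chloroprop-2-en-1-yl)-3,6-dimethyl-1-benzofuran-2(3H)-one | Cc1ccc2c(c1)OC(=O)[C@@]2(C)CC(Cl)=C
F5 | step 3 | 2-[(3S)-5-chloro-2-hydroxy-2,3-dimethylhex-5-en-3-yl]-5-methylphenol | Cc1ccc([C@](C)(CC(Cl)=C)C(C)(C)O)c(O)c1
F6 | step 6 | (2S)-2-(2-hydroxy-4-methylphenyl)-N-methoxy-N,2-dimethylpent-4-ynamide | Cc1ccc([C@](C)(CC#C)C(=O)N(C)OC)c(O)c1
F7 | step 6 | (2S)-2-[2-(tert-butyldimethylsilyloxy)-4-methylphenyl]-N-methoxy-N,2-dimethylpent-4-ynamide | Cc1ccc([C@](C)(CC#C)C(=O)N(C)OC)c(O[Si](C)(C)C(C)(C)C)c1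
F8 | step 6 | (3S)-3-[2-(tert-butyldimethylsilyloxy)-4-methylphenyl]-3-methylhex-5-yn-2-one | Cc1ccc([C@](C)(CC#C)C(C)=O)c(O[Si](C)(C)C(C)(C)C)c1
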